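**The trap.** You divide the charge of nucleophile by a fixed price per electrophile turned over, and the flask refuses that count.

| setting | spring | autumn | Monday's | Wednesday's | Tuesday's |
|---|---|---|---|---|---|
| electrophile | 0.020 M | 0.020 M | 0.020 M | 0.020 M | 0.020 M |
| nucleophile | 1.5 equiv | 3.6 equiv | 1.80 equiv | 1.20 equiv | 2.70 equiv |
| remark | run made earlier | run made earlier |  |  |  |
| time |  |  | 4.0 min | 4.0 min | 4.0 min |

| run | time / s | electrophile / % | target / % |
|---|---|---|---|
| spring | 10.0 | 54.1 | 46.7 |
| spring | 30.0 | 43.6 | 55.2 |
| spring | 60.0 | 42.2 | 58.4 |
| spring | 80.0 | 38.6 | 59.8 |
| spring | 120 | 39.0 | 63.2 |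
| autumn | 25.0 | 18.9 | 83.6 |
| autumn | 50.0 | 14.2 | 86.8 |
| autumn | 80.0 | 10.3 | 89.2 |
| autumn | 90.0 | 9.7 | 90.3 |
| autumn | 120 | 10.5 | 91.1 |

(scatter of a reading: 1 percentage point)

- steps thought possible: nucleophile + acid set free <-> protonated nucleophile; acid set free + target -> side product; electrophile + nucleophile -> acid set free + target; 2 nucleophile -> homo dimer

* part of the electrophile that has reacted at the end, Monday's
* part of the electrophile that has reacted at the end, Wednesday's
* part of the electrophile that has reacted at the end, Tuesday's
* what raising the equivalents of nucleophile from its lowest to its highest value here does to the part of the electrophile that has reacted (changes below 5 percentage points count as none) (no change / it rises / it falls)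

**Two prices.** Let x be c(electrophile) as a fraction of its start, read from the last flat readings: 38.8% in the spring run and 10.2% in the autumn run. Each electrophile turned over has then cost 2.45 equiv of nucleophile in spring and 4.01 equiv in autumn, so the price climbs as the electrophile thins.

**The rule.** Try a price that grows as s/x. Summed over a run, it gives x = exp(−n/s), with n the equivalents charged. Spring gives s = 1.58 equiv and autumn 1.57 equiv. These are two separate runs that agree, so I carry their mean 1.58 equiv as s, the charge per e-fold: the equivalents that cut the electrophile left by the factor e.

**The curve.** Over the first 10.0 s of the spring run the electrophile falls on average at 0.0459 /s of its charge, an average taken across the bend and not the slope at the very start. That chord, drawn on, would meet the level at 13.3 s, which gives the rough place of the knee. Between 60.0 s and 120 s the slope reads 5.33 × 10⁻⁴ /s, while autumn's last readings stand still within the scatter. My levels for the part reacted are 53.2% for Wednesday's, 68.0% for Monday's and 81.9% for Tuesday's. Held to 4.0 min, spring's tail would add 6.40% of the charge, and I commit to the levels plus part of that. The span of 29 percentage points passes 5 points, so the part reacted rises.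

**The forecast.** It says 69% for Monday's, 54% for Wednesday's and 83% for Tuesday's, and it rises, a point above my levels, on this ground: “This looks like the nucleophile running out, not equilibrium.”

**The flasks.** Monday's gives 73.5%, Wednesday's 58.9% and Tuesday's 86.8%; it rises, by 28 points.

    nucleophile + acid set free ⇌ protonated nucleophile, settled at all times (K = 13000 /M)
    acid set free + target → side product (k = 0.0460 /M/s)
    electrophile + nucleophile → acid set free + target (k = 5.60 /M/s)
    2 nucleophile → homo dimer (k = 2.30 /M/s)

**Same rule.** Counted at the end of each flask, s comes to 1.35 equiv for Monday's, 1.35 equiv for Wednesday's and 1.33 equiv for Tuesday's. That is steady across the flasks, and 0.230 equiv below the 1.58 equiv taken from readings ending at 2 min. A neighbour of Wednesday's with 3.00 equiv of nucleophile is reckoned from 1.35 equiv at 89.2% reacted, and it gives 89.6%. In Wednesday's the nucleophile, the limiting reagent, stands at 0.47% of its charge at the end. The rise across the flasks is owed to the equivalents of nucleophile charged: Tuesday's stands at 86.8% reacted, and with Wednesday's charge in its place at 58.9%.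

(All runs are calculated on assumed constants, and the scatter is random.)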